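**Plan**
- Retrosynthesis cuts the benzene ring itself at three ring bonds, C4–C5, C6–C1 and C1–C2. The pieces are tricos-1-yne (C5, C6 and the C21 chain), one CO ligand (C1 and the phenol oxygen) and a chromium (2-methoxyvinyl)(methoxy)carbene (C2, C3, C4 and both OMe groups).
- Enabling feature: the free OH at C1 is para to the OMe at C4 on the benzene ring, which is the hydroquinone monomethyl ether pattern a Dötz benzannulation delivers. The C6-alkyl/C5-H edge maps onto a terminal alkyne and the C2-OMe/C3-H edge onto a 2-methoxyvinyl group.
- Forward: docosan-1-ol → docosanal → tricos-1-yne (steps 1–2); methyl vinyl ether → (Z)-1-bromo-2-methoxyethene → carbene complex (steps 3–4). The two branches meet in step 5, where the only ring forms in one operation with the free OH and both OMe groups already differentiated.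
- Stereochemistry: none to set; only regiochemistry matters, and the terminal alkyne fixes it (chain ortho to OH).

Key step: step 5

Remark: the target has no stereocentre and no stereogenic double bond, so it is achiral and "single enantiomer" calls for no stereocontrol. Intermediate 5 is racemic and its centre is destroyed in the same flask.

**Step 1**
Reactants: 1 docosan-1-ol
Product: 2 docosanal
Conditions: TEMPO (10 mol%), PhI(OAc)2 (1.1 equiv), CH2Cl2, 25–30 °C
Reagents that add atoms: none
Why: Piancatelli–Margarita oxidation, in which the TEMPO-derived oxoammonium ion (regenerated by PhI(OAc)2) should take the primary alcohol to the aldehyde and stop there in the absence of water.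

**Step 2**
Reactants: 2 docosanal
Product: 3 tricos-1-yne
Conditions: Ohira–Bestmann reagent (1.3 equiv), K2CO3 (2 equiv), MeOH/THF 1:1, rt
Reagents that add atoms: dimethyl (1-diazo-2-oxopropyl)phosphonate, CC(=O)C(=[N+]=[N-])P(=O)(OC)OC
Why: Ohira–Bestmann variant of the Seyferth–Gilbert homologation, in which the diazomethylphosphonate anion olefinates the aldehyde and the resulting diazoalkene loses N2 with a 1,2-hydride shift to give the terminal alkyne under a carbonate base mild enough for an enolisable aldehyde.

**Step 3**
Reactants: 4 methoxyethene (methyl vinyl ether)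
Product: 6 (Z)-1-bromo-2-methoxyethene, via 1,2-dibromo-1-methoxyethane 5 (not isolated)
Conditions: Br2 (1.0 equiv), CH2Cl2, −78 °C; then PhNEt2 (1.3 equiv), 90 °C; fractional distillation
Reagents that add atoms: bromine, BrBr
Why: Bromination of the enol ether followed by amine-induced dehydrobromination of the α-bromo ether through its oxocarbenium ion, which should give mainly the cis (Z) β-bromo enol ether as the ethyl analogue does (cis preference of 1,2-diheteroatom alkenes).

**Step 4**
Reactants: 6 (Z)-1-bromo-2-methoxyethene; 7 hexacarbonylchromium(0)
Product: 10 pentacarbonyl[(2Z)-1,3-dimethoxyprop-2-en-1-ylidene]chromium(0), via (Z)-2-methoxyvinyllithium 8 (not isolated), via lithium acylchromate 9 (not isolated)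
Conditions: t-BuLi (2.0 equiv), Et2O, −78 °C; 7, THF, −78 to 0 °C; solvent exchange; Me3OBF4, CH2Cl2, 0 °C
Reagents that add atoms: trimethyloxonium tetrafluoroborate, C[O+](C)C.F[B-](F)(F)F
Why: Fischer carbene synthesis, in which bromine–lithium exchange with retention gives the Z vinyllithium (lithium and methoxy are cis, so anti elimination is not possible), this adds to a CO ligand of 7, and the hard Meerwein salt methylates the acylchromate oxygen.

**Step 5**
Reactants: 3 tricos-1-yne; 10 pentacarbonyl[(2Z)-1,3-dimethoxyprop-2-en-1-ylidene]chromium(0)
Product: 12 6-n-heneicosyl-2,4-dimethoxyphenol, via arene tricarbonylchromium complex 11 (not isolated)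
Conditions: 3 (1.5 equiv), THF (0.3 M in 10), 55 °C, Ar, dark; then air, Et2O/MeCN, rt
Reagents that add atoms: none
Why: Proposed new method: thermal loss of one cis-CO from 10 should let alkyne 3 bind and insert into the Cr=C bond with its unsubstituted terminus on the carbene carbon, after which CO insertion gives an η4-dienylketene whose ketene carbon closes onto the methoxy-bearing vinyl carbon, and enolisation gives the arene as its Cr(CO)3 complex 11, which air demetalates. The closest known reaction type is the Dötz benzannulation of alkenyl(alkoxy)carbene chromium complexes with terminal alkynes, including 3-furyl carbenes in which the closing carbon also bears oxygen; the untested element is an open-chain 2-methoxyvinyl group. The single ring (the benzene ring) closes by 6π-electrocyclisation of the dienylketene, a formal [3+2+1] assembly that forms C4–C5, C6–C1 and C1–C2. No stereocentre results, because the sp3 carbon of the transient cyclohexa-2,4-dienone is lost on enolisation, so the alkene geometry of 10 is immaterial. The step needs regioselective insertion (chain ortho to OH), which the large/small contrast of a terminal alkyne secures, and CO insertion in preference to five-ring formation, which chromium, an alkoxy rather than amino donor, an ethereal solvent and a high alkyne concentration should favour. Aerobic demetalation is chosen because cerium(IV) would oxidise the electron-rich phenol to a quinone.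

**Compound list**
1 | docosan-1-ol | CCCCCCCCCCCCCCCCCCCCCCO | starting material
2 | docosanal | CCCCCCCCCCCCCCCCCCCCCC=O | intermediate
3 | tricos-1-yne | CCCCCCCCCCCCCCCCCCCCCC#C | intermediate
4 | methoxyethene (methyl vinyl ether) | COC=C | starting material
5 | 1,2-dibromo-1-methoxyethane (racemic) | COC(Br)CBr | intermediate
6 | (Z)-1-bromo-2-methoxyethene | CO/C=C\Br | intermediate
7 | hexacarbonylchromium(0) | O=C=[Cr](=C=O)(=C=O)(=C=O)(=C=O)=C=O | starting material
8 | (Z)-2-methoxyvinyllithium | [Li]/C=C\OC | intermediate
9 | lithium pentacarbonyl[(2Z)-3-methoxyprop-2-enoyl]chromate | [Li+].[O-]C(/C=C\OC)=[Cr](=C=O)(=C=O)(=C=O)(=C=O)=C=O | intermediate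
10 | pentacarbonyl[(2Z)-1,3-dimethoxyprop-2-en-1-ylidene]chromium(0) | CO/C=C\C(OC)=[Cr](=C=O)(=C=O)(=C=O)(=C=O)=C=O | intermediate
11 | tricarbonyl[η6-(6-heneicosyl-2,4-dimethoxyphenol)]chromium(0) (η6 bonding not expressible in SMILES; arene and Cr(CO)3 fragment joined by a dot) | CCCCCCCCCCCCCCCCCCCCCc1cc(OC)cc(OC)c1O.O=C=[Cr](=C=O)=C=O | intermediate
12 | 6-n-heneicosyl-2,4-dimethoxyphenol (achiral) | CCCCCCCCCCCCCCCCCCCCCc1cc(OC)cc(OC)c1O | target

**Step count**
Total steps: 5. Longest linear sequence: 3 steps (1 → 2 → 5, or 3 → 4 → 5).

**Steps most likely to fail**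

1. Step 5 (proposed new method). The alkyne-inserted vinylcarbene may cyclise before taking up CO (five-ring formation), or the donor-stabilised carbene may lose CO so slowly that alkyne oligomerisation takes over. The fallback uses known chemistry and sets out from docosanal 2. Pinnick oxidation (NaClO2, NaH2PO4, 2-methyl-2-butene) would give docosanoic acid F1. Coupling with N-hydroxyphthalimide (DIC, DMAP) would give 1,3-dioxoisoindolin-2-yl docosanoate F2. Nickel-catalysed decarboxylative cross-electrophile coupling with commercial 1-iodo-3,5-dimethoxybenzene (NiBr2·glyme, dtbbpy, Zn, DMA) would give 1-heneicosyl-3,5-dimethoxybenzene F3. Vilsmeier–Haack formylation (POCl3, DMF), ortho to the chain and para to a methoxy group, would give 2-heneicosyl-4,6-dimethoxybenzaldehyde F4. Baeyer–Villiger (Dakin-type) oxidation with mCPBA would give 2-heneicosyl-4,6-dimethoxyphenyl formate F5, and KOH/MeOH would hydrolyse it, coming back to the route at 12.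

2. Step 4. The vinyllithium may be lost by proton abstraction or elimination before it reaches the metal carbonyl, or the enol ether may be hydrolysed during alkylation and work-up. The fallback reverses the polarity of carbene assembly and sets out from 7. Reduction with C8K in THF would give dipotassium pentacarbonylchromate F6. Acylation with (E)-3-methoxyacryloyl chloride F7 (from commercial (E)-3-methoxyacrylic acid and oxalyl chloride) would give potassium pentacarbonyl[(2E)-3-methoxyprop-2-enoyl]chromate F8. O-Methylation with Me3OBF4 would give pentacarbonyl[(2E)-1,3-dimethoxyprop-2-en-1-ylidene]chromium(0) F9. This E isomer would be used in step 5 in place of 10 and comes back to the route at 11, since the alkene geometry is lost in the ring closure.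

3. Step 3. Geometric purity may erode during dehydrobromination (the E isomer would eliminate lithium methoxide on lithiation), and the volatile product may be lost on distillation.

**Further compounds**
F1 | step 5 | docosanoic acid | CCCCCCCCCCCCCCCCCCCCCC(=O)O
F2 | step 5 | 1,3-dioxoisoindolin-2-yl docosanoate | CCCCCCCCCCCCCCCCCCCCCC(=O)ON1C(=O)c2ccccc2C1=O
F3 | step 5 | 1-heneicosyl-3,5-dimethoxybenzene | CCCCCCCCCCCCCCCCCCCCCc1cc(OC)cc(OC)c1
F4 | step 5 | 2-heneicosyl-4,6-dimethoxybenzaldehyde | CCCCCCCCCCCCCCCCCCCCCc1cc(OC)cc(OC)c1C=O
F5 | step 5 | 2-heneicosyl-4,6-dimethoxyphenyl formate | CCCCCCCCCCCCCCCCCCCCCc1cc(OC)cc(OC)c1OC=O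
F6 | step 4 | dipotassium pentacarbonylchromate(2−) | [K+].[K+].O=C=[Cr-2](=C=O)(=C=O)(=C=O)=C=O
F7 | step 4 | (E)-3-methoxyacryloyl chloride | CO/C=C/C(Cl)=O
F8 | step 4 | potassium pentacarbonyl[(2E)-3-methoxyprop-2-enoyl]chromate | [K+].[O-]C(/C=C/OC)=[Cr](=C=O)(=C=O)(=C=O)(=C=O)=C=O
F9 | step 4 | pentacarbonyl[(2E)-1,3-dimethoxyprop-2-en-1-ylidene]chromium(0) | CO/C=C/C(OC)=[Cr](=C=O)(=C=O)(=C=O)(=C=O)=C=O
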